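Count the Q.

| flask | E | Q | J | remark | time |
|---|---|---|---|---|---|
| noon | 0.050 M | 0.018 M (in portions, 3) | 0.050 M | run made earlier; portions every 15 min |  |
| spring | 0.050 M | 0.080 M (in portions, 3) | 0.050 M | run made earlier; portions every 15 min |  |
| green | 0.050 M | 0.0300 M | 0.0500 M | everything together at the start | 50 min |
| red | 0.050 M | 0.0900 M (in portions, 3) | 0.0500 M | the portions of Q follow each other after 15 min, the first at the start | 50 min |

- noon (time / min: X / %): 8.00: 0.5; 15.0: 1.7; 20.0: 0; 30.0: 0; 40.0: 0
- spring (time / min: X / %): 8.00: 1.0; 15.0: 0.7; 20.0: 4.3; 30.0: 6.3; 40.0: 14.5

(standard deviation of a reading: 1 percentage point)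

- the earlier runs were read with a standard deviation of 1 percentage point

* the winner by amount of X, in percent of the E charged; "neither" if no more than 2 percentage points parts them (green / red / neither)
* how much X is there at the end, in percent of the E charged: green
* how much X is there at the end, in percent of the E charged: red

X has two ligands exchanged, so each X takes two Q, and for full conversion Q is the limiting reagent in both flasks, at 0.600 and 1.80 Q per E charged. I therefore expect X to grow with the square of the Q present, and I weigh each minute by the square of the fraction of the charge that has gone in. Spring up to 40.0 min then counts as 18.3 min at full charge, red up to 50 min as 28.3 min, and green keeps its whole 50 min.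

Multiplying by the squared charge relative to spring gives 0.384 for green and 1.96 for red. This dose ratio says how many spring readings of 14.5% a flask makes. My reckoning is therefore 5.56% in green and 28.4% in red, with red ahead. Noon at 40.0 min comes to 0.734%, and its reading of 0% lies within the scatter.

Is one number enough? It treats Q as staying at its charge, yet X by itself takes 18.1% of spring's Q, 18.5% of green's and 31.5% of red's. These shares count Q in X by itself, and whatever else takes Q is not in them, so I hold both figures as rough.

The forecast says red, with 6% for green and 25% for red, lower than my red: “Loss of Q and E and released J pull this down to about 25 %.”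

The flask gives red, with green at 6.97% and red at 25.2%.

    E + Q ⇌ J + L (K = 1.60, k = 0.00750 L mol⁻¹ s⁻¹)
    L + Q ⇌ J + X (K = 21.0, k = 0.0130 L mol⁻¹ s⁻¹)
    X ⇌ G (K = 0.690, k = 2.10 × 10⁻⁴ s⁻¹)

Green stands at 0.481 spring readings against its ratio of 0.384, and red at 1.74 against 1.96. The largest single effect between the two flasks is the difference in concentration of Q : green with red's charge of Q reaches 31.5% instead of 6.97%, a shift of 25 points. A neighbour of green with 0.051 M of Q has the ratio 1.11, which foretells 16.1%, and it gives 15.4%; with 0.12 M the ratio 6.14 foretells 89.0%, but the flask gives 42.1%.

The readings stem from a simulated flask on assumed constants, and the scatter is random.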